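## Analysis of the target

- The target is an achiral heptameric phlorotannin of the fuhalol kind. Seven benzene rings (lettered A to G in the order of the SMILES string) form one unbranched chain through six diaryl ether oxygens. It carries seventeen free phenolic hydroxyls and no stereocentre, so the problem is one of C–O connectivity and of oxidation-prone functionality.
- Numbering used below: in rings A, B, C, E, F and G, C1 bears the oxygen that points to the ring A end of the chain (a free OH in ring A). C4 bears the oxygen that points to the ring G end (a free OH in ring G). C3 and C5 bear hydroxyls. Ring D has the ether oxygen to ring C on C1, hydrogen on C2, hydroxyls on C3, C4 and C5, and the ether oxygen to ring E on C6.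
- The six bridges therefore join C4 of A to C1 of B, C4 of B to C1 of C, C4 of C to C1 of D, C6 of D to C1 of E, C4 of E to C1 of F, and C4 of F to C1 of G.
- The feature that the route is built on: every bridge oxygen sits on a ring carbon flanked by two oxygen-bearing carbons (C4 of rings A, B, C, E, F; C6 of ring D). That carbon always stands para (C4 to C1 in rings A, B, C, E, F) or ortho (C6 to C1 in ring D) to the carbon whose oxygen continues the chain toward ring A. This is the atom pattern of a para- or an ortho-quinone diazide, with the diazo group on the hindered carbon and the carbonyl oxygen where the chain goes on.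
- Rings A, B, C, E, F and G share one 1,2,3,5-tetraoxygenated pattern. Ring D is the same 3,4,5-trioxygenated phenol as ring G with one more ether oxygen ortho to C1, which gives the chain its single ortho kink.
- The free polyphenol, above all the pyrogallol-type rings D and G, should autoxidise readily in air and base. Free hydroxyls may therefore appear only at the very end, under neutral conditions that spare diaryl ethers.
- The difficulty is that each bridge joins two electron-rich rings at a di-ortho-oxygenated carbon, the worst case for copper- or palladium-mediated etherification and for nucleophilic aromatic substitution. This must be done six times, in a fixed order, with the ortho kink placed exactly.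

## Retrosynthetic reasoning

**17 from 16.** The last disconnection cuts no skeletal bond; it cleaves the sixteen O–benzyl bonds of 16. Compound 16 already has the free hydroxyl on C1 of ring A, because the last chain-growth step sets that oxygen free. All other hydroxyls travel as benzyl ethers. Hydrogenolysis is neutral and reductive, the conditions under which a seventeenfold phenol with two pyrogallol-type rings can be expected to survive, and diaryl ethers are inert to it.

**16 from 15 and 7, 15 from 14 and 7, 14 from 13 and 7.** In rings A, B and C the O–C4 bond is cut, not the O–C1 bond. Cutting at the hindered carbon turns each of these rings into the same para-quinone diazide 7, with the diazo group on C4 between the two benzyloxy groups and the carbonyl on C1. In the forward sense a carbene generated at C4 with a divalent rhodium catalyst inserts into the O–H bond of the chain end. The ring aromatises, and its carbonyl oxygen becomes the hydroxyl on C1, which is the nucleophile of the next round. The gain is one step per ring, no protecting-group operation between rounds, and a hindered C–O bond made by attack of a small O–H group on a carbene rather than by reductive elimination at a crowded metal centre. The forward reaction has to insert once per round, which is steered by using the growing phenol in excess.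

**13 from 9 and 12 (key disconnection).** The O–C6 bond of ring D is cut. Ring D is the one ring whose two bridge oxygens are ortho to each other, so its carbonyl must be ortho to the diazo carbon: the ortho-quinone diazide 12. After insertion the carbonyl oxygen of 12 is the hydroxyl on C1 of ring D, exactly the oxygen that carries the chain on to ring C. The cut is placed here and not at O–C1 of ring E, because C1 of ring E has no handle that would make it electrophilic, whereas C6 of ring D is a natural carbene carbon. The forward reaction has to form the most congested ether of the molecule, between the oxygens on C1 and C5 of ring D, on a trimeric phenol.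

**9 from 8 and 7, 8 from 3 and 7.** Rings E and F are cut at O–C4 in the same way as rings A to C. The chain starts from phenol 3, which is ring G with its three adjacent oxygens already in place, and grows from ring G toward ring A.

**7 from 4 via 5 and 6; 12 from 3 via 10 and 11; 3 from 1 via 2.** The diazo carbons are the positions where the parent phenols are most nucleophilic: para to the hydroxyl in 4, and ortho in 3, whose para position is blocked. The C–H bond is turned into C–N by azo coupling, reductive cleavage and diazotisation. This copies the logic of the presumed biosynthesis, in which the phenol oxygen of one unit attacks a ring carbon of an oxidised neighbour; 7 and 12 are isolable stand-ins for that oxidised unit. Phenol 3 is used twice, as ring G and as the precursor of ring D, and comes from aldehyde 1 through formate 2.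

## Alternatives that were turned down

**Alternative 1:** the textbook route, an iterative Ullmann ether synthesis.
- Disconnection: each O–C1 bond, between a 2,6-bis(benzyloxy)phenol and an aryl bromide.
- Forward key step: the chain grows from ring A, starting with the hindered phenol A1 (2,4,6-tris(benzyloxy)phenol). Copper-catalysed coupling with the monomer bromide A2 (5-bromo-1,3-bis(benzyloxy)-2-(methoxymethoxy)benzene) is followed by unmasking of the next hindered phenol.
- Reason for rejection: every one of the six couplings pairs a di-ortho-alkoxy, weakly nucleophilic phenoxide with an electron-rich aryl bromide. Both features slow the copper cycle, so high temperatures and hydrodebromination are to be expected, worst at ring D, where the phenol is flanked by an aryloxy and a benzyloxy group. Each ring costs two steps plus a monomer synthesis, and ring D needs a building block of its own, so the route would run well beyond twenty steps. It does not use the para or ortho relation of the oxygens at all.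

**Alternative 2:** nucleophilic aromatic substitution followed by Baeyer–Villiger oxidation.
- Disconnection: the same O–C4 bonds as in the chosen route, with the electrophile being the para-formyl aryl fluoride A3 (3,5-bis(benzyloxy)-4-fluorobenzaldehyde). Ring D would come from A4 (3,4,5-tris(benzyloxy)-2-fluorobenzaldehyde).
- Forward key step: a phenoxide displaces fluoride, and peracid oxidation of the formyl group unveils the next phenol.
- Reason for rejection: the fluorine of A3 lies between two π-donating alkoxy groups and is activated by a single para formyl group. The Meisenheimer adduct is poorly stabilised and crowded, so forcing conditions in polar aprotic solvents would be needed on ever larger, air- and base-sensitive phenoxides. Each bond costs two steps (twelve for the six bonds), and A3 and A4 need several steps themselves. The same logic with bromides and copper is kept only as a fallback.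

**Alternative 3:** biomimetic direct oxidative C–O coupling.
- Disconnection: the O–C4 bonds, by dehydrogenative coupling of two free phenols.
- Forward key step: for example, 4 is oxidised to its phenoxonium ion and trapped at C4 by the hydroxyl of 3. This gives the dienone A5 (3,5-bis(benzyloxy)-4-[3,4,5-tris(benzyloxy)phenoxy]cyclohexa-2,5-dien-1-one), which would tautomerise to 8.
- Reason for rejection: the para-alkoxyphenol 3 is oxidised more easily than 4 and would go to a quinone. Carbon–carbon coupling at the nucleophilic ring positions competes with O-attack. The product 8 is again an oxidisable phenol, so neither chain length nor ring order can be controlled, and the ortho junction at ring D cannot be directed. The chosen route keeps this polarity but stores the oxidation state in a diazo group, so each oxidised unit is made and used one at a time.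

Key step: step 10

Remark: aldehyde 1, phenol 4 and benzenediazonium tetrafluoroborate are taken as purchasable. The azo compounds 5 and 10 are drawn as E isomers. Where a phenol is used in excess in an insertion step, the surplus is meant to be recovered and reused.

## Route

Step 1
Reactants: 1 3,4,5-tris(benzyloxy)benzaldehyde
Product: 3 3,4,5-tris(benzyloxy)phenol, via aryl formate 2 (not isolated)
Conditions: mCPBA, CH2Cl2, 0 °C to rt; then K2CO3 (cat.), MeOH, rt
Reagents that add atoms: m-chloroperoxybenzoic acid (mCPBA), O=C(OO)c1cccc(Cl)c1
Why: Baeyer–Villiger oxidation of an electron-rich benzaldehyde: the trialkoxyaryl group migrates in the Criegee adduct to give formate 2, and methanolysis cleaves it to phenol 3, which serves as ring G and as the precursor of ring D; benzyl ethers are inert to both reagents.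

Step 2
Reactants: 4 3,5-bis(benzyloxy)phenol
Product: 5 3,5-bis(benzyloxy)-4-[(E)-phenyldiazenyl]phenol
Conditions: PhN2+ BF4−, NaHCO3, THF/H2O, 0 °C
Reagents that add atoms: benzenediazonium tetrafluoroborate, N#[N+]c1ccccc1.F[B-](F)(F)F
Why: Azo coupling (electrophilic aromatic substitution) on a strongly activated phenol; attack para to the hydroxyl, at C4 between the two benzyloxy groups, should dominate because the slim diazonium ion is little affected by the flanking groups, and any ortho isomer would be removed by chromatography. One equivalent of the diazonium salt avoids double coupling.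

Step 3
Reactants: 5 3,5-bis(benzyloxy)-4-[(E)-phenyldiazenyl]phenol
Product: 6 4-amino-3,5-bis(benzyloxy)phenol
Conditions: Na2S2O4, THF/H2O, 50 °C
Reagents that add atoms: none
Why: Reductive cleavage of the azo N=N bond by dithionite, the classical way from azo dyes to aminophenols; benzyl ethers are untouched, aniline is separated when 6 is taken into cold aqueous base, and the air-sensitive 6 is used at once.

Step 4
Reactants: 6 4-amino-3,5-bis(benzyloxy)phenol
Product: 7 3,5-bis(benzyloxy)-4-diazocyclohexa-2,5-dien-1-one
Conditions: t-BuONO, TFA (cat.), THF, −10 to 0 °C, dark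
Reagents that add atoms: tert-butyl nitrite, CC(C)(C)ON=O
Why: Diazotisation of a 4-aminophenol; the hydroxyarenediazonium ion loses its phenolic proton to give the neutral para-quinone diazide, here stabilised by the two benzyloxy donors next to the diazo carbon. It is kept cold and dark and made in small batches.

Step 5
Reactants: 3 3,4,5-tris(benzyloxy)phenol; 7 3,5-bis(benzyloxy)-4-diazocyclohexa-2,5-dien-1-one
Product: 8 3,5-bis(benzyloxy)-4-[3,4,5-tris(benzyloxy)phenoxy]phenol (rings F and G, free OH on C1 of ring F)
Conditions: Rh2(OAc)4 (2 mol %), 4 Å MS, PhCF3, 60 °C, dark; 7 added slowly to 3 (3 equiv)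
Reagents that add atoms: none
Why: Proposed new method: Rh2(OAc)4 should convert 7 into a rhodium-bound 4-oxocyclohexa-2,5-dienylidene whose carbene carbon (the future C4 of ring F) takes up the hydroxyl oxygen of 3, and proton transfer to the ring oxygen aromatises the adduct to 8; the closest known reaction type is the Rh2(OAc)4-catalysed O–H insertion of 1,2-diazonaphthoquinones and cyclic 2-diazo-1,3-diketones into alcohols and phenols. The threefold excess of 3 and slow addition of 7 should hold back a second insertion into the new hydroxyl of 8, which would in any case give 9.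

Step 6
Reactants: 8 3,5-bis(benzyloxy)-4-[3,4,5-tris(benzyloxy)phenoxy]phenol; 7 3,5-bis(benzyloxy)-4-diazocyclohexa-2,5-dien-1-one
Product: 9 3,5-bis(benzyloxy)-4-{3,5-bis(benzyloxy)-4-[3,4,5-tris(benzyloxy)phenoxy]phenoxy}phenol (rings E, F and G, free OH on C1 of ring E)
Conditions: Rh2(OAc)4 (2 mol %), 4 Å MS, PhCF3, 60 °C, dark; 7 added slowly to 8 (2.5 equiv)
Reagents that add atoms: none
Why: Proposed new method: the same carbene O–H insertion as in step 5 (rhodium-bound 4-oxocyclohexadienylidene from 7, attack by the C1 hydroxyl of ring F, aromatisation of the new ring E); the closest known reaction type is the Rh2(OAc)4-catalysed O–H insertion of diazonaphthoquinones and 2-diazo-1,3-diketones into alcohols and phenols. Excess 8, recovered afterwards, limits a second insertion, which here would lead off the route.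

Step 7
Reactants: 3 3,4,5-tris(benzyloxy)phenol
Product: 10 3,4,5-tris(benzyloxy)-2-[(E)-phenyldiazenyl]phenol
Conditions: PhN2+ BF4−, NaHCO3, THF/H2O, 0 °C
Reagents that add atoms: benzenediazonium tetrafluoroborate, N#[N+]c1ccccc1.F[B-](F)(F)F
Why: Azo coupling of a phenol whose para position is blocked: the only activated C–H positions are the equivalent C2 and C6, so the nitrogen can enter only ortho to the hydroxyl and next to a benzyloxy group, the future C6 of ring D. Weakly basic, cold conditions limit electron-transfer oxidation of the electron-rich phenol.

Step 8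
Reactants: 10 3,4,5-tris(benzyloxy)-2-[(E)-phenyldiazenyl]phenol
Product: 11 2-amino-3,4,5-tris(benzyloxy)phenol
Conditions: Na2S2O4, THF/H2O, 50 °C
Reagents that add atoms: none
Why: Dithionite cleavage of the ortho-hydroxyazo compound to the ortho-aminophenol and aniline, as in step 3; benzyl ethers survive and the product is used directly.

Step 9
Reactants: 11 2-amino-3,4,5-tris(benzyloxy)phenol
Product: 12 3,4,5-tris(benzyloxy)-6-diazocyclohexa-2,4-dien-1-one
Conditions: t-BuONO, TFA (cat.), THF, −10 to 0 °C, dark
Reagents that add atoms: tert-butyl nitrite, CC(C)(C)ON=O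
Why: Diazotisation of a 2-aminophenol gives the neutral ortho-quinone diazide, the class of diazo compound best known from diazonaphthoquinones; exclusion of light and heat avoids premature Wolff rearrangement.

Step 10
Reactants: 9 3,5-bis(benzyloxy)-4-{3,5-bis(benzyloxy)-4-[3,4,5-tris(benzyloxy)phenoxy]phenoxy}phenol; 12 3,4,5-tris(benzyloxy)-6-diazocyclohexa-2,4-dien-1-one
Product: 13 2-(3,5-bis(benzyloxy)-4-{3,5-bis(benzyloxy)-4-[3,4,5-tris(benzyloxy)phenoxy]phenoxy}phenoxy)-3,4,5-tris(benzyloxy)phenol (rings D to G, ten benzyl ethers, free OH on C1 of ring D)
Conditions: Rh2(OAc)4 (2 mol %), 4 Å MS, PhCF3, 50 °C, dark; 12 added slowly to 9 (1.5 equiv)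
Reagents that add atoms: none
Why: Proposed new method: Rh2(OAc)4 should extrude dinitrogen from the ortho-quinone diazide 12 and give a rhodium-bound 2-oxocyclohexadienylidene at C6 of the future ring D; the hydroxyl oxygen of 9 adds to this electrophilic carbon, and proton transfer from the resulting oxonium ylide to the neighbouring ring oxygen frees the catalyst and aromatises ring D, so that the C6–O bond, the pentaoxygenated arene and the free C1 hydroxyl that carries the chain on arise in one event. The closest known reaction type is the O–H insertion of carbenes made with Rh2(OAc)4 from 1,2-diazonaphthoquinones and from cyclic 2-diazo-1,3-diketones into alcohols and phenols; new are a monocyclic trialkoxy ortho-quinone diazide and a phenol of this size. No ring is closed and no stereocentre is formed; what the step builds is the most congested ether of the target, at C6 of ring D between the oxygens on C1 and C5, while it joins ring D to the E–F–G trimer. Three selectivities are needed. Oxygen rather than carbon attack by 9: rhodium carbenes take the hydroxyl lone pair of a phenol faster than its ring carbons, and a non-polar solvent without base suppresses azo coupling of 12 at C2 and C6 of ring E. A single insertion: the hydroxyl set free on C1 of ring D lies next to the new bulky aryloxy group on C6, whereas the hydroxyl of 9 is flanked by two C–H, so 9 in 1.5-fold excess should outrun 13. Carbene capture rather than Wolff ring contraction or attack of the carbene on the phenyl ring of the C5 benzyl ether: metal catalysis at 50 °C in the dark replaces heat or light, and a high standing concentration of 9 with slow addition of 12 favours the bimolecular path.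

Step 11
Reactants: 13 tetrameric phenol (rings D to G, free OH on C1 of ring D); 7 3,5-bis(benzyloxy)-4-diazocyclohexa-2,5-dien-1-one
Product: 14 pentameric phenol: 3,5-bis(benzyloxy)-4-(aryloxy)phenol whose aryl group is 13 bound through the oxygen on C1 of ring D (rings C to G, twelve benzyl ethers, free OH on C1 of ring C)
Conditions: Rh2(OAc)4 (2 mol %), 4 Å MS, PhCF3, 60 °C, dark; 7 added slowly to 13 (2 equiv)
Reagents that add atoms: none
Why: Proposed new method: carbene O–H insertion as in step 5, the rhodium-bound 4-oxocyclohexadienylidene from 7 being attacked by the C1 hydroxyl of ring D and aromatising to ring C; the closest known reaction type is the Rh2(OAc)4-catalysed O–H insertion of diazonaphthoquinones and 2-diazo-1,3-diketones into alcohols and phenols. Excess 13 is needed because its hydroxyl is more screened than that of 14; the product of a second insertion is 15 and is not lost.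

Step 12
Reactants: 14 pentameric phenol (rings C to G, free OH on C1 of ring C); 7 3,5-bis(benzyloxy)-4-diazocyclohexa-2,5-dien-1-one
Product: 15 hexameric phenol: 3,5-bis(benzyloxy)-4-(aryloxy)phenol whose aryl group is 14 bound through the oxygen on C1 of ring C (rings B to G, fourteen benzyl ethers, free OH on C1 of ring B)
Conditions: Rh2(OAc)4 (2 mol %), 4 Å MS, PhCF3, 60 °C, dark; 7 added slowly to 14 (2 equiv)
Reagents that add atoms: none
Why: Proposed new method: the same insertion of the rhodium-bound 4-oxocyclohexadienylidene from 7 into the O–H bond on C1 of ring C, with aromatisation to ring B; the closest known reaction type is the Rh2(OAc)4-catalysed O–H insertion of diazonaphthoquinones and 2-diazo-1,3-diketones into alcohols and phenols. Excess 14 limits double insertion, whose product would be 16.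

Step 13
Reactants: 15 hexameric phenol (rings B to G, free OH on C1 of ring B); 7 3,5-bis(benzyloxy)-4-diazocyclohexa-2,5-dien-1-one
Product: 16 hexadeca-O-benzyl heptamer: 3,5-bis(benzyloxy)-4-(aryloxy)phenol whose aryl group is 15 bound through the oxygen on C1 of ring B (rings A to G, sixteen benzyl ethers, free OH on C1 of ring A)
Conditions: Rh2(OAc)4 (2 mol %), 4 Å MS, PhCF3, 60 °C, dark; 7 added slowly to 15 (2 equiv)
Reagents that add atoms: none
Why: Proposed new method: the same insertion of the rhodium-bound 4-oxocyclohexadienylidene from 7 into the O–H bond on C1 of ring B, with aromatisation to ring A, whose former carbonyl oxygen is the free C1 hydroxyl of the target; the closest known reaction type is the Rh2(OAc)4-catalysed O–H insertion of diazonaphthoquinones and 2-diazo-1,3-diketones into alcohols and phenols. Excess 15 limits a further, useless insertion into 16.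

Step 14
Reactants: 16 hexadeca-O-benzyl heptamer
Product: 17 CNP0304148.0 (heptameric fuhalol, seventeen free hydroxyls)
Conditions: H2 (1 atm), Pd(OH)2/C, THF/MeOH, rt, degassed
Reagents that add atoms: none
Why: Catalytic hydrogenolysis of sixteen aryl benzyl ethers; diaryl ether C–O bonds and the arene rings are not reduced under these conditions, and a neutral, oxygen-free work-up protects the pyrogallol-type rings D and G.

## Compound list

1 | 3,4,5-tris(benzyloxy)benzaldehyde | O=Cc1cc(OCc9ccccc9)c(OCc9ccccc9)c(OCc9ccccc9)c1 | starting material
2 | 3,4,5-tris(benzyloxy)phenyl formate | O=COc1cc(OCc9ccccc9)c(OCc9ccccc9)c(OCc9ccccc9)c1 | intermediate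
3 | 3,4,5-tris(benzyloxy)phenol | Oc1cc(OCc9ccccc9)c(OCc9ccccc9)c(OCc9ccccc9)c1 | intermediate
4 | 3,5-bis(benzyloxy)phenol | Oc1cc(OCc9ccccc9)cc(OCc9ccccc9)c1 | starting material
5 | 3,5-bis(benzyloxy)-4-[(E)-phenyldiazenyl]phenol | Oc1cc(OCc9ccccc9)c(/N=N/c9ccccc9)c(OCc9ccccc9)c1 | intermediate
6 | 4-amino-3,5-bis(benzyloxy)phenol | Nc1c(OCc9ccccc9)cc(O)cc1OCc9ccccc9 | intermediate
7 | 3,5-bis(benzyloxy)-4-diazocyclohexa-2,5-dien-1-one | O=C1C=C(OCc9ccccc9)C(=[N+]=[N-])C(OCc9ccccc9)=C1 | intermediate
8 | 3,5-bis(benzyloxy)-4-[3,4,5-tris(benzyloxy)phenoxy]phenol (rings F, G) | Oc1cc(OCc9ccccc9)c(Oc2cc(OCc9ccccc9)c(OCc9ccccc9)c(OCc9ccccc9)c2)c(OCc9ccccc9)c1 | intermediate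
9 | 3,5-bis(benzyloxy)-4-{3,5-bis(benzyloxy)-4-[3,4,5-tris(benzyloxy)phenoxy]phenoxy}phenol (rings E, F, G) | Oc1cc(OCc9ccccc9)c(Oc2cc(OCc9ccccc9)c(Oc3cc(OCc9ccccc9)c(OCc9ccccc9)c(OCc9ccccc9)c3)c(OCc9ccccc9)c2)c(OCc9ccccc9)c1 | intermediate
10 | 3,4,5-tris(benzyloxy)-2-[(E)-phenyldiazenyl]phenol | Oc1cc(OCc9ccccc9)c(OCc9ccccc9)c(OCc9ccccc9)c1/N=N/c1ccccc1 | intermediate
11 | 2-amino-3,4,5-tris(benzyloxy)phenol | Nc1c(O)cc(OCc9ccccc9)c(OCc9ccccc9)c1OCc9ccccc9 | intermediate
12 | 3,4,5-tris(benzyloxy)-6-diazocyclohexa-2,4-dien-1-one | O=C1C=C(OCc9ccccc9)C(OCc9ccccc9)=C(OCc9ccccc9)C1=[N+]=[N-] | intermediate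
13 | tetrameric phenol, rings D to G: 2-(3,5-bis(benzyloxy)-4-{3,5-bis(benzyloxy)-4-[3,4,5-tris(benzyloxy)phenoxy]phenoxy}phenoxy)-3,4,5-tris(benzyloxy)phenol | Oc1cc(OCc9ccccc9)c(OCc9ccccc9)c(OCc9ccccc9)c1Oc1cc(OCc9ccccc9)c(Oc2cc(OCc9ccccc9)c(Oc3cc(OCc9ccccc9)c(OCc9ccccc9)c(OCc9ccccc9)c3)c(OCc9ccccc9)c2)c(OCc9ccccc9)c1 | intermediate
14 | pentameric phenol, rings C to G, twelve benzyl ethers, free OH on C1 of ring C | Oc1cc(OCc9ccccc9)c(Oc2cc(OCc9ccccc9)c(OCc9ccccc9)c(OCc9ccccc9)c2Oc2cc(OCc9ccccc9)c(Oc3cc(OCc9ccccc9)c(Oc4cc(OCc9ccccc9)c(OCc9ccccc9)c(OCc9ccccc9)c4)c(OCc9ccccc9)c3)c(OCc9ccccc9)c2)c(OCc9ccccc9)c1 | intermediate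
15 | hexameric phenol, rings B to G, fourteen benzyl ethers, free OH on C1 of ring B | Oc1cc(OCc9ccccc9)c(Oc2cc(OCc9ccccc9)c(Oc3cc(OCc9ccccc9)c(OCc9ccccc9)c(OCc9ccccc9)c3Oc3cc(OCc9ccccc9)c(Oc4cc(OCc9ccccc9)c(Oc5cc(OCc9ccccc9)c(OCc9ccccc9)c(OCc9ccccc9)c5)c(OCc9ccccc9)c4)c(OCc9ccccc9)c3)c(OCc9ccccc9)c2)c(OCc9ccccc9)c1 | intermediate
16 | hexadeca-O-benzyl heptamer, rings A to G, free OH on C1 of ring A | Oc1cc(OCc9ccccc9)c(Oc2cc(OCc9ccccc9)c(Oc3cc(OCc9ccccc9)c(Oc4cc(OCc9ccccc9)c(OCc9ccccc9)c(OCc9ccccc9)c4Oc4cc(OCc9ccccc9)c(Oc5cc(OCc9ccccc9)c(Oc6cc(OCc9ccccc9)c(OCc9ccccc9)c(OCc9ccccc9)c6)c(OCc9ccccc9)c5)c(OCc9ccccc9)c4)c(OCc9ccccc9)c3)c(OCc9ccccc9)c2)c(OCc9ccccc9)c1 | intermediate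
17 | CNP0304148.0 | Oc1cc(O)c(Oc2cc(O)c(Oc3cc(O)c(Oc4cc(O)c(O)c(O)c4Oc4cc(O)c(Oc5cc(O)c(Oc6cc(O)c(O)c(O)c6)c(O)c5)c(O)c4)c(O)c3)c(O)c2)c(O)c1 | target

## Step count and least certain steps

Total step count: 14. Longest linear sequence: 10 steps (4 → 5 → 6 → 7 → 8 → 9 → 13 → 14 → 15 → 16 → 17, steps 2, 3, 4, 5, 6, 10, 11, 12, 13 and 14).

**Step 10 (key step, proposed new method).** The most likely failure is loss of the ortho-quinone diazide 12 before the bulky phenol 9 captures the carbene. This could happen by Wolff ring contraction, by attack of the carbene on the phenyl ring of the neighbouring benzyl ether, or by arylation at ring carbons of 9 instead of insertion into its O–H bond. The fallback uses known chemistry. It sets out from 9, with aldehyde 1 as the source of ring D, and comes back at 13.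
- Bromination of 1 with NBS gives 2-bromo-3,4,5-tris(benzyloxy)benzaldehyde F1.
- Ullmann coupling of 9 with F1 (CuI, N,N-dimethylglycine, Cs2CO3, dioxane, 100 °C), in which the ortho formyl group activates the bromide, gives the diaryl ether aldehyde F2.
- Baeyer–Villiger oxidation and methanolysis as in step 1 turn the formyl group into the hydroxyl on C1 of ring D, which is 13.

**Step 11 (proposed new method).** The most likely failure is loss of chain-length control. The hydroxyl of 13 is screened by the ortho aryloxy group, while the product 14 offers an unhindered hydroxyl, so further insertion into the product and carbene attack on the many electron-rich ring C–H positions may consume 7. The fallback uses known chemistry, sets out from 13 and comes back at 14.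
- Commercial 4-bromo-3,5-dihydroxybenzoic acid is perbenzylated (BnBr, K2CO3) to benzyl 4-bromo-3,5-bis(benzyloxy)benzoate F3.
- Reduction with i-Bu2AlH gives [4-bromo-3,5-bis(benzyloxy)phenyl]methanol F4.
- Oxidation with MnO2 gives 4-bromo-3,5-bis(benzyloxy)benzaldehyde F5.
- Ullmann coupling of 13 with F5 (CuI, N,N-dimethylglycine, Cs2CO3, dioxane, 100 °C) gives aldehyde F6. Its formyl group cannot react further, so exactly one ring is added.
- Baeyer–Villiger oxidation and methanolysis give 14.

**Step 5 (proposed new method, first use of 7).** The most likely failure is slow or unselective carbene transfer from the donor-stabilised diazide. Azo coupling or C-arylation at the nucleophilic C2 and C6 of phenol 3 could compete with O–H insertion, or unimolecular decay of the carbene could dominate. The fallback uses known chemistry, sets out from 3 and comes back at 8: Ullmann coupling of 3 with F5 gives 3,5-bis(benzyloxy)-4-[3,4,5-tris(benzyloxy)phenoxy]benzaldehyde F7, and Baeyer–Villiger oxidation with methanolysis gives 8. The same two-step cycle could stand in for steps 6, 12 and 13.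

**Step 14.** The most likely failure is incomplete hydrogenolysis, through catalyst fouling and poor solubility of partly debenzylated intermediates, together with oxidative degradation of the free polyphenol during isolation. The fallback sets out from 16 and comes back at 17 without a new intermediate: cleavage of all benzyl ethers with BCl3 and pentamethylbenzene as cation scavenger in CH2Cl2 at −78 °C, with a methanol quench and work-up under argon.

## Further compounds

F1 | step 10 | 2-bromo-3,4,5-tris(benzyloxy)benzaldehyde | O=Cc1cc(OCc9ccccc9)c(OCc9ccccc9)c(OCc9ccccc9)c1Br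
F2 | step 10 | 2-(3,5-bis(benzyloxy)-4-{3,5-bis(benzyloxy)-4-[3,4,5-tris(benzyloxy)phenoxy]phenoxy}phenoxy)-3,4,5-tris(benzyloxy)benzaldehyde | O=Cc1cc(OCc9ccccc9)c(OCc9ccccc9)c(OCc9ccccc9)c1Oc1cc(OCc9ccccc9)c(Oc2cc(OCc9ccccc9)c(Oc3cc(OCc9ccccc9)c(OCc9ccccc9)c(OCc9ccccc9)c3)c(OCc9ccccc9)c2)c(OCc9ccccc9)c1
F3 | step 11 | benzyl 4-bromo-3,5-bis(benzyloxy)benzoate | O=C(OCc9ccccc9)c1cc(OCc9ccccc9)c(Br)c(OCc9ccccc9)c1
F4 | step 11 | [4-bromo-3,5-bis(benzyloxy)phenyl]methanol | OCc1cc(OCc9ccccc9)c(Br)c(OCc9ccccc9)c1
F5 | step 11 | 4-bromo-3,5-bis(benzyloxy)benzaldehyde | O=Cc1cc(OCc9ccccc9)c(Br)c(OCc9ccccc9)c1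
F6 | step 11 | 3,5-bis(benzyloxy)-4-(aryloxy)benzaldehyde whose aryl group is 13 bound through the oxygen on C1 of ring D | O=Cc1cc(OCc9ccccc9)c(Oc2cc(OCc9ccccc9)c(OCc9ccccc9)c(OCc9ccccc9)c2Oc2cc(OCc9ccccc9)c(Oc3cc(OCc9ccccc9)c(Oc4cc(OCc9ccccc9)c(OCc9ccccc9)c(OCc9ccccc9)c4)c(OCc9ccccc9)c3)c(OCc9ccccc9)c2)c(OCc9ccccc9)c1
F7 | step 5 | 3,5-bis(benzyloxy)-4-[3,4,5-tris(benzyloxy)phenoxy]benzaldehyde | O=Cc1cc(OCc9ccccc9)c(Oc2cc(OCc9ccccc9)c(OCc9ccccc9)c(OCc9ccccc9)c2)c(OCc9ccccc9)c1
F0 | step 14 | none | none
A1 | alternative 1 | 2,4,6-tris(benzyloxy)phenol | Oc1c(OCc9ccccc9)cc(OCc9ccccc9)cc1OCc9ccccc9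
A2 | alternative 1 | 5-bromo-1,3-bis(benzyloxy)-2-(methoxymethoxy)benzene | COCOc1c(OCc9ccccc9)cc(Br)cc1OCc9ccccc9
A3 | alternative 2 | 3,5-bis(benzyloxy)-4-fluorobenzaldehyde | O=Cc1cc(OCc9ccccc9)c(F)c(OCc9ccccc9)c1
A4 | alternative 2 | 3,4,5-tris(benzyloxy)-2-fluorobenzaldehyde | O=Cc1cc(OCc9ccccc9)c(OCc9ccccc9)c(OCc9ccccc9)c1F
A5 | alternative 3 | 3,5-bis(benzyloxy)-4-[3,4,5-tris(benzyloxy)phenoxy]cyclohexa-2,5-dien-1-one | O=C1C=C(OCc9ccccc9)C(Oc2cc(OCc9ccccc9)c(OCc9ccccc9)c(OCc9ccccc9)c2)C(OCc9ccccc9)=C1
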